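## Retrosynthetic overview

1. The target is (3S,5R,6S,3'R,6'R)-lutein 5,6-epoxide dipalmitate. The last step is a double O-acylation, and the C40 chain comes from C15 (ε) ylide + C10 dialdehyde + C15 (epoxy) ylide by two Wittig couplings.
2. ε end group: the C7' carboxamide comes from retro-Claisen opening of the C2'–C7' bond of a bridged 1,3-diketone. That diketone derives from a 4-silyloxybicyclo[3.1.1]heptenone, which is made from an open-chain dienyl ketene by a crossed intramolecular [2+2] that forms C1'–C2' and C6'–C7' in one operation.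
3. Enabling feature: in the ε ring the gem-dimethyl carbon C1' is flanked by C2'H2 and C6'H, C6' bears C7', and O–C3' stands next to C2'. C7' can therefore be lent to C2' as a ketene carbon (temporary cyclobutanone C1'–C2'–C7'–C6'). The Me2C1'=C6'H polarity dictates the crossed closure, and C3' as a ketone later lets C2' leave C7'.
4. Stereo relay: an aldol-derived C3' carbinol sets C6' in the key step, and C3' is then re-set by CBS reduction. C3 comes from (4R,6R)-actinol, and C5/C6 from a Sharpless epoxidation.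
5. Ring order: cyclobutanone and ε carbocycle close together in the key step, and the cyclobutanone is opened again two steps later. The left carbocycle is bought and its oxirane is closed in the side branch.

Key step: step 7

Assumption: (4R,6R)-actinol, (S)-HYTRA, the isobutenyl boronate, the C5 phosphonate and the C10 dialdehyde are taken as catalogue compounds. Carotenoid numbering (primed for the ε half) is used for positions.

## Route

Step 1
Reactants: 1 but-2-yn-1-ol
Product: 2 (Z)-3-iodobut-2-en-1-ol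
Conditions: Red-Al, THF, 0 °C → rt; then I2, −78 → 0 °C; aq. Rochelle salt
Reagents that add atoms: iodine, II
Why: Hydroxyl-directed trans-hydroalumination of the propargylic alcohol puts aluminium on the distal alkyne carbon and iodinolysis with retention should give only the Z-iodoalkene, the geometry that later holds C3' and C6' cis across C4'=C5'.

Step 2
Reactants: 2 (Z)-3-iodobut-2-en-1-ol
Product: 3 (Z)-3-iodobut-2-enal
Conditions: activated MnO2, CH2Cl2, rt, dark
Reagents that add atoms: none
Why: Neutral heterogeneous allylic alcohol oxidation with manganese dioxide should stop at the enal and leave the Z-iodoalkene untouched.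

Step 3
Reactants: 4 (S)-2-hydroxy-1,2,2-triphenylethyl acetate [(S)-HYTRA]; 3 (Z)-3-iodobut-2-enal
Product: 5 (1S)-2-hydroxy-1,2,2-triphenylethyl (3S,4Z)-3-hydroxy-5-iodohex-4-enoate
Conditions: LDA (2.1 equiv), THF, −78 → 0 °C; then 3, THF/2-methylbutane, −125 °C; AcOH quench
Reagents that add atoms: none
Why: Auxiliary-controlled acetate aldol addition: the doubly lithiated (S)-triphenylglycol acetate adds through one enolate face, so the new carbinol centre (later C3') should form with S configuration, any minor diastereomer being removable by crystallisation.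

Step 4
Reactants: 5 aldol ester
Product: 6 (3S,4Z)-3-hydroxy-5-iodohex-4-enoic acid
Conditions: LiOH, THF/MeOH/H2O, 0 °C → rt; then 1 M HCl to pH 3
Reagents that add atoms: lithium hydroxide, [Li+].[OH-]
Why: Ester saponification by acyl–oxygen cleavage frees the β-hydroxy acid and the recoverable diol without touching the carbinol centre.

Step 5
Reactants: 6 (3S,4Z)-3-hydroxy-5-iodohex-4-enoic acid
Product: 8 (3S,4Z)-3-[(tert-butyldimethylsilyl)oxy]-5-iodohex-4-enoic acid, via silyl ester 7 (not isolated)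
Conditions: TBSCl (2.3 equiv), imidazole, DMF, rt; then AcOH/THF/H2O, rt
Reagents that add atoms: tert-butyldimethylsilyl chloride, CC(C)(C)[Si](C)(C)Cl
Why: Silyl ether formation covers the alcohol, and the much more labile silyl ester formed alongside is hydrolysed selectively under mild aqueous acid.

Step 6
Reactants: 8 silyloxy iodo acid; 9 2-methylprop-1-enylboronic acid pinacol ester
Product: 10 (3S,4Z)-3-[(tert-butyldimethylsilyl)oxy]-5,7-dimethylocta-4,6-dienoic acid
Conditions: Pd(dppf)Cl2 (cat.), aq. NaOH, THF, 40 °C; then 1 M HCl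
Reagents that add atoms: none
Why: Suzuki–Miyaura coupling of an alkenyl iodide proceeds with retention, so the Z-trisubstituted C4'=C5' bond and the Me2C=CH terminus of the diene are installed in one operation.

Step 7
Reactants: 10 (3S,4Z)-3-[(tert-butyldimethylsilyl)oxy]-5,7-dimethylocta-4,6-dienoic acid
Product: 13 (1S,4R,5S)-4-[(tert-butyldimethylsilyl)oxy]-2,7,7-trimethylbicyclo[3.1.1]hept-2-en-6-one, via acid chloride 11 (not isolated), via ketene 12 (not isolated)
Conditions: 1-chloro-N,N,2-trimethylprop-1-en-1-amine, CH2Cl2, 0 °C; then slow addition to i-Pr2NEt, toluene, reflux, high dilution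
Reagents that add atoms: none
Why: The acid chloride is dehydrochlorinated to aldoketene 12, whose electrophilic central carbon (C7') bonds to the less substituted carbon C6' of the Me2C1'=C6'H unit while the positive charge building up at tertiary C1' is quenched by the ketene α-carbon C2', an asynchronous [π2s+π2a] cycloaddition. The closest known reaction type is the intramolecular ketene–alkene [2+2] cycloaddition of ketenes that carry a three-atom tether to a 2-methylprop-1-enyl terminus, which gives 7,7-dimethylbicyclo[3.1.1]heptan-6-ones. Two rings close at once in the crossed (bridged) mode: the cyclobutanone C1'–C2'–C7'–C6' by the [2+2] event itself and the six-membered ε carbocycle C1'–C6' by the new C1'–C2' bond, C6'–C7' being the second bond formed. The new stereocentres C2' and C6' are locked cis by the two one-atom bridges, and their absolute sense is set by C3': the silyloxy group has to lie on the carbonyl-bridge side because the other approach would press it against the endo methyl group of the C1' bridge, so (3S) should give (6'S). The step needs crossed rather than fused regiochemistry, cyclisation rather than dimerisation, and survival of the β-silyloxy group; the gem-dimethyl polarisation of the alkene, the Z-C4'=C5' bond that holds C2' over C1', high dilution, and chloride as the better leaving group secure these. A minor facial isomer would be a diastereomer and is removed here, so the configurational purity of C6' is fixed at this stage.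

Step 8
Reactants: 13 silyloxy bicyclic ketone
Product: 14 (1S,4R,5S)-4-hydroxy-2,7,7-trimethylbicyclo[3.1.1]hept-2-en-6-one
Conditions: HF·pyridine, THF, 0 °C → rt
Reagents that add atoms: none
Why: Fluoride-driven Si–O cleavage under buffered non-basic conditions should free the allylic alcohol without the retro-aldol opening that a basic fluoride source could start in this β-hydroxy ketone.

Step 9
Reactants: 14 hydroxy bicyclic ketone
Product: 16 (1R)-N-methoxy-N,2,6,6-tetramethyl-4-oxocyclohex-2-ene-1-carboxamide, via bridged diketone 15 (not isolated)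
Conditions: activated MnO2, CH2Cl2, rt; filter; filtrate + MeONHMe (free base), 0 °C → rt
Reagents that add atoms: N,O-dimethylhydroxylamine, CNOC
Why: Allylic oxidation gives a strained non-enolisable bridged 1,3-diketone, and retro-Claisen aminolysis follows because the weakly basic amine adds to the cyclobutanone carbonyl C7' and the C2'–C7' bond breaks with release of ring strain and departure of C2' as the enolate of the C3' enone, which removes the temporary ring and leaves C6' untouched with R configuration.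

Step 10
Reactants: 16 keto amide
Product: 17 (1R,4R)-4-hydroxy-N-methoxy-N,2,6,6-tetramethylcyclohex-2-ene-1-carboxamide
Conditions: (S)-Me-CBS (cat.), BH3·SMe2, toluene, −40 °C; MeOH quench
Reagents that add atoms: none
Why: Corey–Bakshi–Shibata reduction: the (S)-oxazaborolidine treats the alkenyl branch as the large group and should deliver hydride to give the (4R)-allylic alcohol (C3' R, trans to the amide), a minor cis epimer being a separable diastereomer that can be re-oxidised.

Step 11
Reactants: 17 hydroxy amide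
Product: 18 (1R,4R)-4-[(tert-butyldimethylsilyl)oxy]-N-methoxy-N,2,6,6-tetramethylcyclohex-2-ene-1-carboxamide
Conditions: TBSCl, imidazole, DMF, rt
Reagents that add atoms: tert-butyldimethylsilyl chloride, CC(C)(C)[Si](C)(C)Cl
Why: Standard silyl ether formation protects the allylic alcohol for the hydride and ylide steps.

Step 12
Reactants: 18 silyloxy amide
Product: 19 (1R,4R)-4-[(tert-butyldimethylsilyl)oxy]-2,6,6-trimethylcyclohex-2-ene-1-carbaldehyde
Conditions: DIBAL-H, THF, −78 °C; aq. Rochelle salt, 0 °C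
Reagents that add atoms: none
Why: Reduction of an N-methoxy-N-methylamide stops at the chelated tetrahedral intermediate, so the aldehyde appears only on cold neutral work-up, which should keep the α-stereocentre C6' and the β,γ-double bond in place.

Step 13
Reactants: 19 silyloxy aldehyde; 20 ethyl (E)-4-(diethoxyphosphoryl)-3-methylbut-2-enoate
Product: 21 ethyl (2E,4E)-5-{(1R,4R)-4-[(tert-butyldimethylsilyl)oxy]-2,6,6-trimethylcyclohex-2-en-1-yl}-3-methylpenta-2,4-dienoate
Conditions: 20, LiHMDS, THF/DMPU, −78 °C; then 19, −78 → −20 °C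
Reagents that add atoms: none
Why: Horner–Wadsworth–Emmons olefination with the stabilised C5 phosphonate anion at low temperature should add faster than it deprotonates and gives the E-C7'=C8' bond, the E-C9'=C10' bond coming from the reagent.

Step 14
Reactants: 21 C15 dienoate
Product: 22 (2E,4E)-5-{(1R,4R)-4-[(tert-butyldimethylsilyl)oxy]-2,6,6-trimethylcyclohex-2-en-1-yl}-3-methylpenta-2,4-dien-1-ol
Conditions: DIBAL-H (2.2 equiv), CH2Cl2, −78 °C; aq. Rochelle salt
Reagents that add atoms: none
Why: 1,2-Reduction of the dienoate with DIBAL-H gives the dienol and leaves silyl ether and alkenes untouched.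

Step 15
Reactants: 22 C15 dienol
Product: 24 [(2E,4E)-5-{(1R,4R)-4-[(tert-butyldimethylsilyl)oxy]-2,6,6-trimethylcyclohex-2-en-1-yl}-3-methylpenta-2,4-dien-1-yl]triphenylphosphonium bromide, via allylic bromide 23 (not isolated)
Conditions: CBr4, PPh3, CH2Cl2, −20 °C; then PPh3, EtOAc, rt
Reagents that add atoms: carbon tetrabromide, BrC(Br)(Br)Br; triphenylphosphine, c1ccc(cc1)P(c1ccccc1)c1ccccc1
Why: Appel bromination under neutral conditions followed by SN2 quaternisation of triphenylphosphine converts only the primary dienylic alcohol, since the secondary allylic oxygen is silylated.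

Step 16
Reactants: 24 ε-C15 phosphonium bromide; 25 (2E,4E,6E)-2,7-dimethylocta-2,4,6-trienedial
Product: 26 (3R,6R)-3-[(tert-butyldimethylsilyl)oxy]-12'-apo-ε-caroten-12'-al
Conditions: 25 (excess), NaOMe, CH2Cl2/MeOH, 0 °C → rt; then heptane, reflux (Z→E)
Reagents that add atoms: none
Why: Wittig olefination of one aldehyde group of the excess dialdehyde builds C11'=C12', and the Z portion of the new bond should converge on the all-E polyene on thermal equilibration.

Step 17
Reactants: 27 (4R,6R)-4-hydroxy-2,2,6-trimethylcyclohexan-1-one (actinol)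
Product: 28 (4R,6R)-4-[(tert-butyldimethylsilyl)oxy]-2,2,6-trimethylcyclohexan-1-one
Conditions: TBSCl, imidazole, DMF, rt
Reagents that add atoms: tert-butyldimethylsilyl chloride, CC(C)(C)[Si](C)(C)Cl
Why: Silyl ether formation protects the carbinol that becomes C3 of the target.

Step 18
Reactants: 28 silyloxy ketone
Product: 29 (4R)-4-[(tert-butyldimethylsilyl)oxy]-2,6,6-trimethylcyclohex-1-en-1-yl trifluoromethanesulfonate
Conditions: LDA, THF, −78 °C; then PhNTf2, −78 °C → rt
Reagents that add atoms: N-phenylbis(trifluoromethanesulfonimide), O=S(=O)(N(c1ccccc1)S(=O)(=O)C(F)(F)F)C(F)(F)F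
Why: Only one α-carbon of the ketone carries hydrogen, so enol triflate formation is regiochemically unambiguous, the methyl-bearing stereocentre being erased on purpose while the carbinol centre is untouched.

Step 19
Reactants: 29 enol triflate
Product: 30 methyl (4R)-4-[(tert-butyldimethylsilyl)oxy]-2,6,6-trimethylcyclohex-1-ene-1-carboxylate
Conditions: Pd(OAc)2, PPh3 (cat.), CO (1 atm), MeOH, Et3N, DMF, rt
Reagents that add atoms: carbon monoxide, [C-]#[O+]; methanol, CO
Why: Palladium-catalysed alkoxycarbonylation of the enol triflate introduces C7 as an ester on the tetrasubstituted alkene.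

Step 20
Reactants: 30 cyclohexene ester
Product: 31 {(4R)-4-[(tert-butyldimethylsilyl)oxy]-2,6,6-trimethylcyclohex-1-en-1-yl}methanol
Conditions: DIBAL-H (2.2 equiv), CH2Cl2, −78 °C; aq. Rochelle salt
Reagents that add atoms: none
Why: 1,2-Reduction of the conjugated ester gives the allylic alcohol needed as the handle for directed epoxidation.

Step 21
Reactants: 31 allylic alcohol
Product: 32 {(1R,4S,6R)-4-[(tert-butyldimethylsilyl)oxy]-2,2,6-trimethyl-7-oxabicyclo[4.1.0]heptan-1-yl}methanol
Conditions: Ti(Oi-Pr)4, D-(−)-diethyl tartrate (cat.), t-BuOOH, 4 Å MS, CH2Cl2, −20 °C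
Reagents that add atoms: tert-butyl hydroperoxide, CC(C)(C)OO
Why: Sharpless asymmetric epoxidation: with D-(−)-tartrate the titanium-bound peroxide is delivered to the alkene face anti to the silyloxy group, which closes the oxirane and sets C5 (R) and C6 together by reagent control.

Step 22
Reactants: 32 epoxy alcohol
Product: 33 (1S,4S,6R)-4-[(tert-butyldimethylsilyl)oxy]-2,2,6-trimethyl-7-oxabicyclo[4.1.0]heptane-1-carbaldehyde
Conditions: TPAP (cat.), NMO, 4 Å MS, CH2Cl2, rt
Reagents that add atoms: none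
Why: Ley–Griffith oxidation is neutral and should give the epoxy aldehyde, which has no α-hydrogen and so cannot epimerise.

Step 23
Reactants: 33 epoxy aldehyde; 20 ethyl (E)-4-(diethoxyphosphoryl)-3-methylbut-2-enoate
Product: 34 ethyl (2E,4E)-5-{(1S,4S,6R)-4-[(tert-butyldimethylsilyl)oxy]-2,2,6-trimethyl-7-oxabicyclo[4.1.0]heptan-1-yl}-3-methylpenta-2,4-dienoate
Conditions: 20, LiHMDS, THF/DMPU, −78 °C; then 33, −78 → 0 °C
Reagents that add atoms: none
Why: Horner–Wadsworth–Emmons olefination under basic conditions is harmless to the oxirane and gives the E-C7=C8 bond.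

Step 24
Reactants: 34 epoxy dienoate
Product: 35 (2E,4E)-5-{(1S,4S,6R)-4-[(tert-butyldimethylsilyl)oxy]-2,2,6-trimethyl-7-oxabicyclo[4.1.0]heptan-1-yl}-3-methylpenta-2,4-dien-1-ol
Conditions: DIBAL-H (2.2 equiv), CH2Cl2, −78 °C; aq. Rochelle salt
Reagents that add atoms: none
Why: Cold 1,2-reduction of the ester is faster than any attack on the fully substituted oxirane.

Step 25
Reactants: 35 epoxy dienol
Product: 37 [(2E,4E)-5-{(1S,4S,6R)-4-[(tert-butyldimethylsilyl)oxy]-2,2,6-trimethyl-7-oxabicyclo[4.1.0]heptan-1-yl}-3-methylpenta-2,4-dien-1-yl]triphenylphosphonium bromide, via epoxy bromide 36 (not isolated)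
Conditions: CBr4, PPh3, 2,6-lutidine (buffer), CH2Cl2, −20 °C; then PPh3, EtOAc, rt
Reagents that add atoms: carbon tetrabromide, BrC(Br)(Br)Br; triphenylphosphine, c1ccc(cc1)P(c1ccccc1)c1ccccc1
Why: Appel bromination and SN2 quaternisation run without free acid, which should spare the alkenyl oxirane from rearrangement to the furanoid oxide.

Step 26
Reactants: 37 epoxy-C15 phosphonium bromide; 26 C25 aldehyde
Product: 38 (3S,5R,6S,3'R,6'R)-3,3'-bis[(tert-butyldimethylsilyl)oxy]-5,6-epoxy-5,6-dihydro-β,ε-carotene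
Conditions: NaOMe, CH2Cl2/MeOH, 0 °C → rt; then EtOH, reflux (Z→E)
Reagents that add atoms: none
Why: Wittig olefination closes the C40 chain at C11=C12 under basic conditions that leave oxirane, silyl ethers and all five stereocentres untouched, and the Z portion should equilibrate thermally to all-E.

Step 27
Reactants: 38 bis-silyl ether
Product: 39 (3S,5R,6S,3'R,6'R)-5,6-epoxy-5,6-dihydro-β,ε-carotene-3,3'-diol (lutein 5,6-epoxide)
Conditions: TBAF, THF, rt, dark
Reagents that add atoms: none
Why: Fluoride-mediated desilylation is non-acidic and should free both alcohols without epoxide–furanoid rearrangement or ionisation of the allylic C3' oxygen.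

Step 28
Reactants: 39 lutein 5,6-epoxide; 40 palmitoyl chloride
Product: 41 (3S,5R,6S,3'R,6'R)-5,6-epoxy-5,6-dihydro-β,ε-carotene-3,3'-diyl dipalmitate (target)
Conditions: 40 (2.5 equiv), pyridine, DMAP (cat.), CH2Cl2, 0 °C → rt, dark
Reagents that add atoms: none
Why: DMAP-catalysed O-acylation in pyridine esterifies both secondary alcohols with retention, since no C–O bond at C3 or C3' is broken and the medium stays basic for the oxirane.

## Compound list

1 | but-2-yn-1-ol | CC#CCO | starting material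
2 | (Z)-3-iodobut-2-en-1-ol | OC/C=C(C)\I | intermediate
3 | (Z)-3-iodobut-2-enal | O=C/C=C(C)\I | intermediate
4 | (S)-2-hydroxy-1,2,2-triphenylethyl acetate | CC(=O)O[C@@H](c1ccccc1)C(O)(c1ccccc1)c1ccccc1 | starting material
5 | (1S)-2-hydroxy-1,2,2-triphenylethyl (3S,4Z)-3-hydroxy-5-iodohex-4-enoate | O=C(C[C@H](O)/C=C(C)\I)O[C@@H](c1ccccc1)C(O)(c1ccccc1)c1ccccc1 | intermediate
6 | (3S,4Z)-3-hydroxy-5-iodohex-4-enoic acid | OC(=O)C[C@H](O)/C=C(C)\I | intermediate
7 | tert-butyldimethylsilyl (3S,4Z)-3-[(tert-butyldimethylsilyl)oxy]-5-iodohex-4-enoate | CC(C)(C)[Si](C)(C)OC(=O)C[C@H](O[Si](C)(C)C(C)(C)C)/C=C(C)\I | intermediate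
8 | (3S,4Z)-3-[(tert-butyldimethylsilyl)oxy]-5-iodohex-4-enoic acid | OC(=O)C[C@H](O[Si](C)(C)C(C)(C)C)/C=C(C)\I | intermediate
9 | 2-methylprop-1-enylboronic acid pinacol ester | CC(C)=CB1OC(C)(C)C(C)(C)O1 | starting material
10 | (3S,4Z)-3-[(tert-butyldimethylsilyl)oxy]-5,7-dimethylocta-4,6-dienoic acid | OC(=O)C[C@H](O[Si](C)(C)C(C)(C)C)/C=C(C)\C=C(C)C | intermediate
11 | (3S,4Z)-3-[(tert-butyldimethylsilyl)oxy]-5,7-dimethylocta-4,6-dienoyl chloride | ClC(=O)C[C@H](O[Si](C)(C)C(C)(C)C)/C=C(C)\C=C(C)C | intermediate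
12 | (3R,4Z)-3-[(tert-butyldimethylsilyl)oxy]-5,7-dimethylocta-1,4,6-trien-1-one (ketene) | O=C=C[C@H](O[Si](C)(C)C(C)(C)C)/C=C(C)\C=C(C)C | intermediate
13 | (1S,4R,5S)-4-[(tert-butyldimethylsilyl)oxy]-2,7,7-trimethylbicyclo[3.1.1]hept-2-en-6-one | O=C1[C@@H]2[C@H](O[Si](C)(C)C(C)(C)C)C=C(C)[C@H]1C2(C)C | intermediate
14 | (1S,4R,5S)-4-hydroxy-2,7,7-trimethylbicyclo[3.1.1]hept-2-en-6-one | O=C1[C@@H]2[C@H](O)C=C(C)[C@H]1C2(C)C | intermediate
15 | (1S,5S)-2,7,7-trimethylbicyclo[3.1.1]hept-2-ene-4,6-dione | O=C1[C@@H]2C(=O)C=C(C)[C@H]1C2(C)C | intermediate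
16 | (1R)-N-methoxy-N,2,6,6-tetramethyl-4-oxocyclohex-2-ene-1-carboxamide | CON(C)C(=O)[C@H]1C(C)=CC(=O)CC1(C)C | intermediate
17 | (1R,4R)-4-hydroxy-N-methoxy-N,2,6,6-tetramethylcyclohex-2-ene-1-carboxamide | CON(C)C(=O)[C@H]1C(C)=C[C@H](O)CC1(C)C | intermediate
18 | (1R,4R)-4-[(tert-butyldimethylsilyl)oxy]-N-methoxy-N,2,6,6-tetramethylcyclohex-2-ene-1-carboxamide | CON(C)C(=O)[C@H]1C(C)=C[C@H](O[Si](C)(C)C(C)(C)C)CC1(C)C | intermediate
19 | (1R,4R)-4-[(tert-butyldimethylsilyl)oxy]-2,6,6-trimethylcyclohex-2-ene-1-carbaldehyde | O=C[C@H]1C(C)=C[C@H](O[Si](C)(C)C(C)(C)C)CC1(C)C | intermediate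
20 | ethyl (E)-4-(diethoxyphosphoryl)-3-methylbut-2-enoate | CCOC(=O)/C=C(C)/CP(=O)(OCC)OCC | starting material
21 | ethyl (2E,4E)-5-{(1R,4R)-4-[(tert-butyldimethylsilyl)oxy]-2,6,6-trimethylcyclohex-2-en-1-yl}-3-methylpenta-2,4-dienoate | CCOC(=O)/C=C(C)/C=C/[C@H]1C(C)=C[C@H](O[Si](C)(C)C(C)(C)C)CC1(C)C | intermediate
22 | (2E,4E)-5-{(1R,4R)-4-[(tert-butyldimethylsilyl)oxy]-2,6,6-trimethylcyclohex-2-en-1-yl}-3-methylpenta-2,4-dien-1-ol | OC/C=C(C)/C=C/[C@H]1C(C)=C[C@H](O[Si](C)(C)C(C)(C)C)CC1(C)C | intermediate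
23 | (2E,4E)-1-bromo analogue of 22 | BrC/C=C(C)/C=C/[C@H]1C(C)=C[C@H](O[Si](C)(C)C(C)(C)C)CC1(C)C | intermediate
24 | ε-C15 triphenylphosphonium bromide | [Br-].C(/C=C(C)/C=C/[C@H]1C(C)=C[C@H](O[Si](C)(C)C(C)(C)C)CC1(C)C)[P+](c1ccccc1)(c1ccccc1)c1ccccc1 | intermediate
25 | (2E,4E,6E)-2,7-dimethylocta-2,4,6-trienedial | O=C/C(C)=C/C=C/C=C(C)/C=O | starting material
26 | (3R,6R)-3-[(tert-butyldimethylsilyl)oxy]-12'-apo-ε-caroten-12'-al | O=C/C(C)=C/C=C/C=C(C)/C=C/C=C(C)/C=C/[C@H]1C(C)=C[C@H](O[Si](C)(C)C(C)(C)C)CC1(C)C | intermediate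
27 | (4R,6R)-4-hydroxy-2,2,6-trimethylcyclohexan-1-one | O[C@H]1CC(C)(C)C(=O)[C@H](C)C1 | starting material
28 | (4R,6R)-4-[(tert-butyldimethylsilyl)oxy]-2,2,6-trimethylcyclohexan-1-one | CC(C)(C)[Si](C)(C)O[C@H]1CC(C)(C)C(=O)[C@H](C)C1 | intermediate
29 | (4R)-4-[(tert-butyldimethylsilyl)oxy]-2,6,6-trimethylcyclohex-1-en-1-yl trifluoromethanesulfonate | CC1=C(OS(=O)(=O)C(F)(F)F)C(C)(C)C[C@H](O[Si](C)(C)C(C)(C)C)C1 | intermediate
30 | methyl (4R)-4-[(tert-butyldimethylsilyl)oxy]-2,6,6-trimethylcyclohex-1-ene-1-carboxylate | COC(=O)C1=C(C)C[C@@H](O[Si](C)(C)C(C)(C)C)CC1(C)C | intermediate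
31 | {(4R)-4-[(tert-butyldimethylsilyl)oxy]-2,6,6-trimethylcyclohex-1-en-1-yl}methanol | OCC1=C(C)C[C@@H](O[Si](C)(C)C(C)(C)C)CC1(C)C | intermediate
32 | {(1R,4S,6R)-4-[(tert-butyldimethylsilyl)oxy]-2,2,6-trimethyl-7-oxabicyclo[4.1.0]heptan-1-yl}methanol | CC(C)(C)[Si](C)(C)O[C@H]1CC(C)(C)[C@]2(CO)O[C@]2(C)C1 | intermediate
33 | (1S,4S,6R)-4-[(tert-butyldimethylsilyl)oxy]-2,2,6-trimethyl-7-oxabicyclo[4.1.0]heptane-1-carbaldehyde | CC(C)(C)[Si](C)(C)O[C@H]1CC(C)(C)[C@]2(C=O)O[C@]2(C)C1 | intermediate
34 | ethyl (2E,4E)-5-{(1S,4S,6R)-4-[(tert-butyldimethylsilyl)oxy]-2,2,6-trimethyl-7-oxabicyclo[4.1.0]heptan-1-yl}-3-methylpenta-2,4-dienoate | CC(C)(C)[Si](C)(C)O[C@H]1CC(C)(C)[C@]2(/C=C/C(C)=C/C(=O)OCC)O[C@]2(C)C1 | intermediate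
35 | (2E,4E)-5-{(1S,4S,6R)-4-[(tert-butyldimethylsilyl)oxy]-2,2,6-trimethyl-7-oxabicyclo[4.1.0]heptan-1-yl}-3-methylpenta-2,4-dien-1-ol | CC(C)(C)[Si](C)(C)O[C@H]1CC(C)(C)[C@]2(/C=C/C(C)=C/CO)O[C@]2(C)C1 | intermediate
36 | (2E,4E)-1-bromo analogue of 35 | CC(C)(C)[Si](C)(C)O[C@H]1CC(C)(C)[C@]2(/C=C/C(C)=C/CBr)O[C@]2(C)C1 | intermediate
37 | epoxy-C15 triphenylphosphonium bromide | [Br-].CC(C)(C)[Si](C)(C)O[C@H]1CC(C)(C)[C@]2(/C=C/C(C)=C/C[P+](c3ccccc3)(c3ccccc3)c3ccccc3)O[C@]2(C)C1 | intermediate
38 | (3S,5R,6S,3'R,6'R)-3,3'-bis[(tert-butyldimethylsilyl)oxy]-5,6-epoxy-5,6-dihydro-β,ε-carotene | CC(C)(C)[Si](C)(C)O[C@H]1CC(C)(C)[C@]2(/C=C/C(C)=C/C=C/C(C)=C/C=C/C=C(C)/C=C/C=C(C)/C=C/[C@H]3C(C)=C[C@H](O[Si](C)(C)C(C)(C)C)CC3(C)C)O[C@]2(C)C1 | intermediate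
39 | (3S,5R,6S,3'R,6'R)-5,6-epoxy-5,6-dihydro-β,ε-carotene-3,3'-diol | O[C@H]1CC(C)(C)[C@]2(/C=C/C(C)=C/C=C/C(C)=C/C=C/C=C(C)/C=C/C=C(C)/C=C/[C@H]3C(C)=C[C@H](O)CC3(C)C)O[C@]2(C)C1 | intermediate
40 | palmitoyl chloride | CCCCCCCCCCCCCCCC(=O)Cl | starting material
41 | (3S,5R,6S,3'R,6'R)-5,6-epoxy-5,6-dihydro-β,ε-carotene-3,3'-diyl dipalmitate | CCCCCCCCCCCCCCCC(=O)O[C@H]1CC(C)(C)[C@]2(/C=C/C(C)=C/C=C/C(C)=C/C=C/C=C(C)/C=C/C=C(C)/C=C/[C@H]3C(C)=C[C@H](OC(=O)CCCCCCCCCCCCCCC)CC3(C)C)O[C@]2(C)C1 | target

## Step count and risks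

Total step count: 28.
Longest linear sequence: 19 (steps 1–16, then 26–28).

Steps most likely to fail:

**Step 7.** Ketene dimerisation, ene-type proton loss from a C1' methyl group, or thermal loss of silanol may outrun the crossed cycloaddition.
The fallback replaces the ketene by a keteniminium ion, which is more electrophilic and cannot dimerise. It sets out from 10.
- EDC coupling with pyrrolidine gives the pyrrolidine amide F1.
- Tf2O and 2,4,6-collidine in 1,2-dichloroethane convert it into the keteniminium triflate F2.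
- F2 should close in the same crossed sense to the bicyclic iminium triflate F3.
- Hydrolysis with aqueous NaHCO3 gives the ketone, and the route is rejoined at 13.

**Step 9.** Dienolisation toward C6' in the doubly activated product (erosion of configuration) or attack of the amine at the enone carbonyl may intervene.
The fallback cleaves hydrolytically, so that C7' emerges as a carboxylate that lowers the acidity of C6'–H. It sets out from 14.
- Oxidation as before gives 15, which is treated with LiOH in THF/H2O at 0 °C to give the keto acid F4 as its lithium salt.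
- Luche reduction of the salt (NaBH4, CeCl3, MeOH, −78 °C) gives the trans hydroxy acid F5 after separation from its cis epimer.
- EDC coupling with N,O-dimethylhydroxylamine brings the route back at 17.

**Step 13.** Deprotonation of the aldehyde at C6' by the phosphonate anion, with epimerisation or migration of the double bond into conjugation, may compete with addition.
The fallback builds the chain in two stages and starts under base-free conditions. It sets out from 19.
- Heating with the stabilised ylide 1-(triphenylphosphoranylidene)propan-2-one in toluene gives the silyloxy-α-ionone F6, in which C6'–H is no longer α to a carbonyl group.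
- Horner–Wadsworth–Emmons reaction of this ketone with triethyl phosphonoacetate and NaH, with separation of the 9'Z isomer, brings the route back at 21.

Further compounds
F1 | step 7 | 1-{(3S,4Z)-3-[(tert-butyldimethylsilyl)oxy]-5,7-dimethylocta-4,6-dienoyl}pyrrolidine | O=C(C[C@H](O[Si](C)(C)C(C)(C)C)/C=C(C)\C=C(C)C)N1CCCC1
F2 | step 7 | keteniminium triflate derived from F1 | [O-]S(=O)(=O)C(F)(F)F.C1CC[N+](=C=C[C@H](O[Si](C)(C)C(C)(C)C)/C=C(C)\C=C(C)C)C1
F3 | step 7 | pyrrolidinium-1-ylidene (iminium) triflate of ketone 13 | [O-]S(=O)(=O)C(F)(F)F.C1CC[N+](=C2[C@@H]3[C@H](O[Si](C)(C)C(C)(C)C)C=C(C)[C@H]2C3(C)C)C1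
F4 | step 9 | (1R)-2,6,6-trimethyl-4-oxocyclohex-2-ene-1-carboxylic acid | OC(=O)[C@H]1C(C)=CC(=O)CC1(C)C
F5 | step 9 | (1R,4R)-4-hydroxy-2,6,6-trimethylcyclohex-2-ene-1-carboxylic acid | OC(=O)[C@H]1C(C)=C[C@H](O)CC1(C)C
F6 | step 13 | (3E)-4-{(1R,4R)-4-[(tert-butyldimethylsilyl)oxy]-2,6,6-trimethylcyclohex-2-en-1-yl}but-3-en-2-one | CC(=O)/C=C/[C@H]1C(C)=C[C@H](O[Si](C)(C)C(C)(C)C)CC1(C)C
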